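## Structural features

The target 44 is a germacranolide: a ten-membered carbocycle (C1–C10) fused trans across C7–C8 to an α-methylene-γ-butyrolactone made of C11, C12 (carbonyl, bound to O8) and C13 (exocyclic methylene). The large ring carries an E-trisubstituted alkene C1=C10, a cis-4,5-epoxide with the C4 methyl, a free hydroxyl at C6 and an isobutyrate at C9. Six stereocentres run without a gap from C4 to C9 (4S,5R,6S,7S,8R,9S); C6, C7 and C8 are all-syn along the chain and the C8/C9 diol is erythro, so its acetonide is a cis-dioxolane. Fragile groups are the methylene lactone (a Michael acceptor that can also migrate to O6), the epoxide beside a free hydroxyl, the allylic ester, and the 1(10),4-diene of the late intermediates, which strong acid can cyclize across the ring. The real difficulty is closing a medium ring that holds two trisubstituted alkenes of opposite geometry beside a dense stereotetrad. The key step uses the one ring bond that is remote from every stereocentre: C2–C3 joins two allylic methylenes, C2 next to C1=C10 (a π-allyl terminus) and C3 next to the Z-C4=C5 alkene (a seat for a stabilized carbanion), while the cis-dioxolane on C8/C9 and the Z alkene hold both chain ends on one side.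

## Logic of the disconnections

44 ⇒ 43. The two C–O bonds of the epoxide are cut. The epoxide is the most acid-sensitive group and the C6 hydroxyl beside it can deliver the oxidant, so it is made last. Two stereocentres disappear. The forward step must oxidize only C4=C5, on the face of the hydroxyl, and leave C1=C10 and C11=C13 alone.

43 ⇒ 42 ⇒ 41. The O6–Si bond and the acyl C–O bond at O9 are cut. O6 stays silylated until lactone and ester are in place, because a free O6 could take the lactone carbonyl or the acyl group. What remains has a single free hydroxyl. The forward steps must acylate a hindered allylic alcohol and remove silicon without a base that adds to the methylene lactone.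

41 ⇒ 39 ⇒ 37 ⇒ 36. The lactone bond C12–O8 is cut and C12 goes back to a protected primary alcohol, with O8 and O9 tied in a ketal. An acrylate cannot be present during ring closure, where it would trap the C3 carbanion. This removes the Michael acceptor and one ring. Forward, the ketal must open under acid mild enough for the diene and the silyl ether, and the acid must close on O8 only.

36 ⇒ 35 ⇒ 34. Two C3–S bonds are put back. They are what makes C3 a soft nucleophile; the skeleton is unchanged. Forward, they must leave one after the other without shifting or isomerizing C4=C5.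

34 ⇒ 32. The ring bond C2–C3 is cut between the two allylic carbons. No stereocentre is touched and the ring opens to a chain whose ends are bent towards each other. The forward step needs attack at C2 and not at C10, retention of the E alkene, and cyclization faster than oligomerization.

32 ⇒ 31 ⇒ 30 ⇒ 27 ⇒ 26. The carbonate C–O bond, the O–Si bond at O2, the second C3–S bond and the S=O bonds are removed in turn. C3 then carries a plain sulfide that survives the earlier steps. Forward, sulfur is oxidized without touching three alkenes and the second sulfonyl group is added without loss of the Z geometry.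

26 ⇒ 25 ⇒ 24 ⇒ 23. The benzyl ether and ketal C–O bonds are cut, and C12 and O8 are rejoined as a lactone with O9 as an acetate. The lactone is the template that controls C6 and C7. Forward, one hydride reduction opens the lactone and frees O9, and the erythro diol must take the ketal in preference to the other hydroxyls.

23 ⇒ 22 ⇒ 14 + 20. The C6–C7 bond is cut. This splits the molecule into two halves of similar size and creates two stereocentres in the forward step. The addition must go through the γ-carbon C7, anti to the C8 substituent, with the aldehyde substituent equatorial.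

14 ⇒ 13 ⇒ 12 ⇒ 11 ⇒ 3 + 9. The C13–Br bond, the acetate and the ether at C13 are adjusted, and the C8–C9 bond is cut. All lactone carbons come from one furan and the E half from one enal. The forward step must be γ-selective, anti-selective and enantioselective.

3 ⇒ 1 + 2; 9 ⇒ 8 ⇒ 5 ⇒ 4; 20 ⇒ 18 ⇒ 17 ⇒ 15. The C1=C10 alkene, the C–O bond at furan C2, and the C5–C6, C3–S, C5–I and C4–CH3 bonds are cut back to commercial materials. Each forward step has to set or keep one alkene geometry.

## Other disconnections considered

Alternative 1: The C5–C6 bond is cut. In the forward direction the (Z)-alkenyl iodide of A2 would add to its own C6 aldehyde under CrCl2 with catalytic NiCl2 and give the ring allylic alcohol A1. As drawn, A1 has no C13 (C11 is a methylene), so it is a 13-nor lactone and not a dihydro compound; C13 would have to be added afterwards. In its favour, the ring and the C6 carbinol are made together under almost neutral conditions, the Z geometry is carried in unchanged, and lactone and C9 ester are already in place. On step economy after ring closure it would be the better plan, since there is no desulfonylation and no redox detour at C12. Against it, the closure must create the C6 stereocentre inside a forming ten-membered ring, where ring strain and not a reagent picks the aldehyde face. The aldehyde of A2 is branched at C7 and sits β to the lactone oxygen, so epimerization and elimination threaten before cyclization. The later α-methylenation would need an enolate beside the C9 ester and the C6 hydroxyl. Structurally, the chosen bond C2–C3 creates no stereocentre and C5–C6 creates one; mechanistically, an irreversible organochromium addition cannot correct a wrong epimer, while the π-allyl route has only regiochemical and geometric questions. The two are equal in needing high dilution.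

Alternative 2: C1–C10 and C4–C5 are the bonds formed. Enone A4 and cyclobutene A5 would combine by [2+2] photocycloaddition, and heating would open the adduct by cycloreversion and Cope rearrangement to dienone A3. In its favour, the ten-membered ring grows out of a six-membered one with no macrocyclization, and on entropy and concentration this is better than the chosen plan. Both alkene geometries follow from concerted steps, and C6–C8 are set on a cyclohexenone. Against it, an unsymmetrical cyclobutene raises a head-to-head versus head-to-tail question on a crowded enone. The Cope equilibrium is pulled towards A3 only by conjugation with the C9 ketone, and the thermolysis temperature is hard on silyl ether and acetals. A3 carries only two of the three lactone carbons and a C9 ketone, so C11–C13 must be rebuilt and C9 reduced with the right face. Structurally, the chosen plan brings C6–C9 to the ring closure fully functionalized; mechanistically, pericyclic stereospecificity is traded for an equilibrium. Up to the ring the alternative is equal or shorter, after it clearly longer.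

Alternative 3: C8–C9 is formed and C1–C6 broken. The potassium alkoxide of cyclohexenol A7 (KH, 18-crown-6) would undergo a [3,3] shift, and protonation of the C6 enolate at C7 would give ketone A6. In its favour, the ring comes from ring expansion and not from macrocyclization, E-C1=C10 follows from a chair transition state, and C8 and C9 are created in the key step. On stereocentres made in the key step it is the better plan, since the chosen step makes none; on the Z alkene the two are equal, as it is simply the cyclohexene double bond. Against it, A7 needs a (Z)-enol ether and a dihydrofuran on a tertiary carbinol in a defined trans relation. The product enolate has O8 in the β-position and can open the lactol ring by elimination under KH. C7 is set by an uncontrolled protonation, the C6 ketone must be reduced with the right face, C13 is missing and C12 is only at the lactol level. Structurally, it leaves more redox and carbon work after the ring; mechanistically, a strongly basic anionic step is set against a neutral one.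

Key step: step 21

Remarks on the chemistry:
- Locants C1–C13 in the names of 22–43 and of the A and F compounds are those of the germacrane skeleton of 44; "2,3-seco" means that the C2–C3 bond is absent.
- The 8,9-diol is erythro (cis-dioxolane in 32), which syn-dihydroxylation of an E-alkene cannot give; C8 and C9 are therefore set by an anti-selective vinylogous aldol reaction.
- C3 of 32 itself carries both sulfonyl groups; alkylating bis(phenylsulfonyl)methane would insert one carbon too many and lead to an eleven-membered ring, so the two sulfur groups are built up on C3.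
- A1 is treated as the 13-nor lactone that its structure shows.

## Route

Step 1
Reactants: 1 (tert-butyldimethylsilyloxy)acetaldehyde; 2 2-(triphenylphosphoranylidene)propanal
Product: 3 (E)-4-(tert-butyldimethylsilyloxy)-2-methylbut-2-enal
Conditions: toluene, 80 °C
Reagents that add atoms: none
Why: Wittig olefination with the formyl-stabilized ylide is E-selective for trisubstituted enals, which fixes the C1=C10 geometry at the start.

Step 2
Reactants: 4 furan-3-ylmethanol
Product: 5 3-[(4-methoxybenzyloxy)methyl]furan
Conditions: NaH, 4-MeOC6H4CH2Cl, Bu4NI (cat.), THF/DMF, 0 °C → rt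
Reagents that add atoms: 4-methoxybenzyl chloride, COc1ccc(CCl)cc1
Why: Williamson etherification of a primary alcohol; the ether oxygen is the later handle on C13.

Step 3
Reactants: 5 3-[(4-methoxybenzyloxy)methyl]furan
Product: 8 3-[(4-methoxybenzyloxy)methyl]furan-2(5H)-one, via 2-furyllithium 6 (not isolated), via furylboronate 7 (not isolated)
Conditions: n-BuLi, THF, −78 → 0 °C; B(OMe)3, −78 °C → rt; 30% H2O2, AcOH, 0 °C; then Et3N (cat.), CH2Cl2, rt
Reagents that add atoms: hydrogen peroxide, OO
Why: Lithiation of a 3-substituted furan goes to C2, between the ring oxygen and the coordinating ether arm; borylation and C–B oxidation give the 2-hydroxyfuran, which settles as the conjugated butenolide (lithiation–borylation–oxidation).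

Step 4
Reactants: 8 3-[(4-methoxybenzyloxy)methyl]furan-2(5H)-one
Product: 9 2-(tert-butyldimethylsilyloxy)-3-[(4-methoxybenzyloxy)methyl]furan
Conditions: t-BuMe2SiOTf, Et3N, CH2Cl2, 0 °C
Reagents that add atoms: tert-butyldimethylsilyl trifluoromethanesulfonate, CC(C)(C)[Si](C)(C)OS(=O)(=O)C(F)(F)F
Why: Soft enolization and O-silylation are driven by aromatization to the 2-silyloxyfuran (silyl dienol ether formation).

Step 5
Reactants: 3 (E)-4-(tert-butyldimethylsilyloxy)-2-methylbut-2-enal; 9 2-(tert-butyldimethylsilyloxy)-3-[(4-methoxybenzyloxy)methyl]furan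
Product: 11 (8R,9S)-anti aldol butenolide with free C9 hydroxyl, via trichlorosilyl ether 10 (not isolated)
Conditions: SiCl4 (1.1 equiv), (R,R)-N,N′-bis[4,5-dihydro-3,5-dimethyl-4-(3H-dinaphtho[2,1-d:1′,2′-f][1,3,2]diazaphosphepin-4-oxide)]-N,N′-dimethylpentane-1,5-diamine (5 mol%), i-Pr2NEt (10 mol%), CH2Cl2, −78 °C; aq. NaHCO3/KF
Reagents that add atoms: none
Why: Lewis-base-activated SiCl4 vinylogous Mukaiyama aldol reaction: the furan adds through its γ-carbon (C8) to the Re face of the bound aldehyde in an open transition state that should give the anti (erythro) adduct, so C8 (R) and C9 (S) are both set by the chiral catalyst. Conjugated α-branched aldehydes are the preferred substrates of this catalyst class.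

Step 6
Reactants: 11 (8R,9S)-anti aldol butenolide
Product: 12 C9 acetate of 11
Conditions: Ac2O, pyridine, CH2Cl2, 0 °C → rt
Reagents that add atoms: acetic anhydride, CC(=O)OC(C)=O
Why: Acylation of the secondary alcohol with a weak amine base, so that the acidic γ-hydrogen at C8 of the butenolide is not removed.

Step 7
Reactants: 12 C9 acetate
Product: 13 3-(hydroxymethyl)butenolide acetate
Conditions: 2,3-dichloro-5,6-dicyano-1,4-benzoquinone (DDQ), CH2Cl2/pH 7 buffer, 0 °C
Reagents that add atoms: none
Why: Oxidative cleavage of the 4-methoxybenzyl ether by hydride abstraction and hydrolysis; silyl ether, acetate and butenolide are inert.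

Step 8
Reactants: 13 3-(hydroxymethyl)butenolide acetate
Product: 14 3-(bromomethyl)butenolide acetate
Conditions: CBr4, PPh3, CH2Cl2, 0 °C
Reagents that add atoms: carbon tetrabromide, BrC(Br)(Br)Br
Why: Appel bromination of a primary allylic alcohol under neutral conditions.

Step 9
Reactants: 15 prop-2-yn-1-ol
Product: 17 (Z)-3-iodo-2-methylprop-2-en-1-ol, via alkenylmagnesium bromide 16 (not isolated)
Conditions: MeMgBr (3 equiv), CuI (10 mol%), THF, −20 °C → rt; then I2, −78 → 0 °C
Reagents that add atoms: methylmagnesium bromide, C[Mg]Br; iodine, [I][I]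
Why: Copper-catalysed anti-carbomagnesiation of the propargylic alkoxide puts methyl on the carbon next to CH2O and magnesium cis to the alkoxide in a five-membered chelate; iodinolysis with retention gives the Z iodide, which fixes the C4=C5 geometry.

Step 10
Reactants: 17 (Z)-3-iodo-2-methylprop-2-en-1-ol
Product: 18 (Z)-3-iodo-2-methylprop-2-enyl phenyl sulfide
Conditions: PhSSPh, PBu3, THF, rt
Reagents that add atoms: diphenyl disulfide, c1ccc(SSc2ccccc2)cc1
Why: Hata thioetherification: the alkoxyphosphonium ion is displaced by thiolate in an SN2 reaction at the primary allylic carbon, without touching the alkene.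

Step 11
Reactants: 18 (Z)-3-iodo-2-methylprop-2-enyl phenyl sulfide
Product: 20 (Z)-3-methyl-4-(phenylsulfanyl)but-2-enal, via alkenyllithium 19 (not isolated)
Conditions: t-BuLi (2.1 equiv), Et2O, −78 °C; DMF; cold aq. NH4Cl
Reagents that add atoms: N,N-dimethylformamide, CN(C)C=O
Why: Iodine–lithium exchange on an alkenyl iodide and formylation both go with retention of configuration, so the Z enal is obtained.

Step 12
Reactants: 14 3-(bromomethyl)butenolide acetate; 20 (Z)-3-methyl-4-(phenylsulfanyl)but-2-enal
Product: 22 (6R,7S,8R,9S)-β-(hydroxyalkyl)-α-methylene lactone, via allylchromium dichloride 21 (not isolated)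
Conditions: CrCl2 (4 equiv), THF, 0 °C → rt
Reagents that add atoms: none
Why: Nozaki–Hiyama allylation: the trivalent allylchromium adds through its γ-carbon C7 in a six-membered chair transition state and shifts the double bond to C11=C13. The aldehyde comes in on the butenolide face opposite the C8 side chain (C7 trans to C8), and its substituent sits equatorial while C8 occupies the position trans to CH2Cr (O6 anti to C8), which is the behaviour known for 3-(bromomethyl)furan-2(5H)-one.

Step 13
Reactants: 22 (6R,7S,8R,9S)-β-(hydroxyalkyl)-α-methylene lactone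
Product: 23 C6 tert-butyldimethylsilyl ether of 22
Conditions: t-BuMe2SiOTf, 2,6-lutidine, CH2Cl2, −78 °C
Reagents that add atoms: tert-butyldimethylsilyl trifluoromethanesulfonate, CC(C)(C)[Si](C)(C)OS(=O)(=O)C(F)(F)F
Why: Silylation of a hindered secondary alcohol with a non-nucleophilic base that does not add to the methylene lactone.

Step 14
Reactants: 23 C6 silyl ether
Product: 24 seco 8,9,12-triol
Conditions: i-Bu2AlH (8 equiv), CH2Cl2, −78 → 0 °C; aq. potassium sodium tartrate
Reagents that add atoms: none
Why: 1,2-Reduction of the α-methylene lactone gives the 2-methylene-1,4-diol, and the same hydride cleaves the acetate; no stereocentre is touched.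

Step 15
Reactants: 24 seco 8,9,12-triol
Product: 25 8,9-acetonide 12-alcohol
Conditions: Me2C(OMe)2, pyridinium p-toluenesulfonate (cat.), CH2Cl2, rt; brief MeOH quench
Reagents that add atoms: 2,2-dimethoxypropane, COC(C)(C)OC
Why: Ketal exchange: the erythro 1,2-diol closes to the five-membered cis-dioxolane, which is favoured over a seven-membered ketal with the primary hydroxyl.

Step 16
Reactants: 25 8,9-acetonide 12-alcohol
Product: 26 12-O-(4-methoxybenzyl) ether
Conditions: NaH, 4-MeOC6H4CH2Cl, Bu4NI (cat.), THF/DMF, 0 °C → rt
Reagents that add atoms: 4-methoxybenzyl chloride, COc1ccc(CCl)cc1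
Why: Williamson etherification; silyl ethers, ketal and allyl sulfide are stable to the alkoxide.

Step 17
Reactants: 26 12-O-(4-methoxybenzyl) ether
Product: 27 C3 phenyl sulfone
Conditions: (NH4)6Mo7O24·4H2O (10 mol%), 30% H2O2, EtOH, 0 °C → rt
Reagents that add atoms: hydrogen peroxide, OO
Why: Molybdate-catalysed oxidation of sulfide to sulfone is much faster than epoxidation of alkenes that carry no free allylic hydroxyl.

Step 18
Reactants: 27 C3 phenyl sulfone
Product: 30 C3 bis(phenylsulfonyl) compound, via lithiated sulfone 28 (not isolated), via lithiated bis-sulfone 29 (not isolated)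
Conditions: PhSO2F (1.2 equiv), LiN(SiMe3)2 (2.3 equiv, slow addition), THF, −78 °C; AcOH
Reagents that add atoms: benzenesulfonyl fluoride, O=S(=O)(F)c1ccccc1
Why: The α-sulfonyl allyl carbanion attacks sulfur of the sulfonyl fluoride at its α-carbon (sulfonylation of a sulfone carbanion), and the second equivalent of base stores the more acidic product as its anion. Allyl sulfone anions of this kind keep their alkene geometry at low temperature.

Step 19
Reactants: 30 C3 bis(phenylsulfonyl) compound
Product: 31 C2 primary allylic alcohol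
Conditions: HF·pyridine, pyridine, THF, 0 °C
Reagents that add atoms: none
Why: Buffered fluoride removes the unhindered primary silyl ether much faster than the secondary one at C6, which is flanked by the branched C7.

Step 20
Reactants: 31 C2 primary allylic alcohol
Product: 32 C2 allylic methyl carbonate
Conditions: ClCO2Me, pyridine, CH2Cl2, 0 °C
Reagents that add atoms: methyl chloroformate, COC(=O)Cl
Why: O-Acylation of the primary alcohol; pyridine is too weak a base to deprotonate the bis-sulfone.

Step 21
Reactants: 32 C2 allylic methyl carbonate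
Product: 34 ten-membered 3,3-bis(phenylsulfonyl) ring, via π-allylpalladium zwitterion 33 (not isolated)
Conditions: Pd(PPh3)4 (10 mol%), THF, 65 °C, syringe-pump addition to a final 1 mM
Reagents that add atoms: none
Why: Zerovalent palladium ionizes the primary allylic carbonate with loss of CO2, and the methoxide so released deprotonates C3–H (pKa about 12), so no external base is present. The bis(sulfonyl) carbanion then attacks the π-allyl ligand on the face away from the metal, as in the Tsuji–Trost alkylation of allylic carbonates by bis(phenylsulfonyl)methane derivatives, the closest known reaction type. The ring closes by attack at the unsubstituted terminus C2, which puts C1=C10 inside the new ten-membered ring; attack at the fully substituted terminus C10 would give an eight-membered ring with a quaternary carbon and is disfavoured by sterics. No stereocentre is formed; the π-allyl isomer with the branched C9 syn and the methyl anti corresponds to the E alkene and is the preferred one, so the geometry is kept. The cis-dioxolane on C8/C9 and the Z alkene turn both chain ends to the same side, and slow addition favours ring closure over oligomerization. The allylic C–S bonds of substrate and product ionize far more slowly than the carbonate, so the temperature is held at 65 °C or below and the reaction is stopped at full conversion.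

Step 22
Reactants: 34 ten-membered 3,3-bis(phenylsulfonyl) ring
Product: 35 ten-membered 3-(phenylsulfonyl) ring (C3 epimers)
Conditions: SmI2 (3 equiv), THF/MeOH (10:1), −78 → −20 °C
Reagents that add atoms: none
Why: Single-electron reduction cleaves one C–S bond of the geminal bis-sulfone, because the carbanion left behind is sulfonyl-stabilized; methanol protonates it at C3. The remaining mono-sulfone is not reduced without a stronger donor additive.

Step 23
Reactants: 35 ten-membered 3-(phenylsulfonyl) ring
Product: 36 (1(10)E,4Z)-ten-membered diene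
Conditions: PdCl2[Ph2P(CH2)3PPh2] (5 mol%), LiBHEt3, THF, 0 °C
Reagents that add atoms: none
Why: Palladium-catalysed hydride substitution of an allylic sulfone: ionization gives the C3–C4–C5 π-allyl complex and hydride is delivered to the less hindered terminus C3, so C4=C5 keeps its place and its Z geometry. This is the method used for prenyl-type sulfones in 1,5-dienes, where dissolving metals scramble the alkene.

Step 24
Reactants: 36 (1(10)E,4Z)-ten-membered diene
Product: 37 C12 primary allylic alcohol
Conditions: 2,3-dichloro-5,6-dicyano-1,4-benzoquinone (DDQ), CH2Cl2/pH 7 buffer, 0 °C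
Reagents that add atoms: none
Why: Oxidative removal of the 4-methoxybenzyl ether; ketal, silyl ether and the isolated alkenes are not affected.

Step 25
Reactants: 37 C12 primary allylic alcohol
Product: 39 C12 acrylic acid, via enal 38 (not isolated)
Conditions: 2,2,6,6-tetramethylpiperidine-1-oxyl (cat.), PhI(OAc)2, CH2Cl2, rt; then NaClO2, NaH2PO4, 2-methylbut-2-ene, t-BuOH/H2O, 0 °C
Reagents that add atoms: sodium chlorite, [Na+].[O-]Cl=O
Why: Oxoammonium oxidation takes the primary allylic alcohol to the enal, and Pinnick oxidation with a hypochlorite scavenger gives the acid without touching the ring alkenes.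

Step 26
Reactants: 39 C12 acrylic acid
Product: 41 9-hydroxy 12,8-lactone with C6 silyl ether, via dihydroxy acid 40 (not isolated)
Conditions: AcOH/H2O (4:1), 40 °C
Reagents that add atoms: none
Why: Weak aqueous acid hydrolyses the dioxolane, and the γ-hydroxy acid closes at once to the five-membered lactone on O8; O6 is silylated and O9 would need a six-membered ring. The trans ring fusion is already fixed by C7 and C8.

Step 27
Reactants: 41 9-hydroxy 12,8-lactone
Product: 42 9-isobutyrate
Conditions: (i-PrCO)2O, 4-(dimethylamino)pyridine (cat.), pyridine, CH2Cl2, 0 °C → rt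
Reagents that add atoms: isobutyric anhydride, CC(C)C(=O)OC(=O)C(C)C
Why: Nucleophile-catalysed acylation of the only free hydroxyl.

Step 28
Reactants: 42 9-isobutyrate
Product: 43 6-hydroxy diene lactone
Conditions: HF·pyridine, THF, 0 °C → rt
Reagents that add atoms: none
Why: Acidic fluoride cleaves the secondary silyl ether without the basic conditions that would move the lactone or the ester to O6 or add to the methylene lactone.

Step 29
Reactants: 43 6-hydroxy diene lactone
Product: 44 target (4S,5R,6S,7S,8R,9S)-epoxide
Conditions: VO(acac)2 [vanadyl bis(acetylacetonate)] (5 mol%), t-BuOOH, CH2Cl2, 0 °C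
Reagents that add atoms: tert-butyl hydroperoxide, CC(C)(C)OO
Why: Hydroxyl-directed epoxidation: the vanadium peroxide bound to O6 reaches only the allylic alkene C4=C5. With H6 eclipsing the alkene (A(1,3) strain from the cis C3), oxygen is delivered from the outer face that carries the hydroxyl, giving the cis-epoxide with 4S,5R; C1=C10 and the electron-poor C11=C13 are left.

## Compound list

1 | (tert-butyldimethylsilyloxy)acetaldehyde | CC(C)(C)[Si](C)(C)OCC=O | starting material
2 | 2-(triphenylphosphoranylidene)propanal | CC(C=O)=P(c1ccccc1)(c1ccccc1)c1ccccc1 | starting material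
3 | (2E)-4-(tert-butyldimethylsilyloxy)-2-methylbut-2-enal | CC(C)(C)[Si](C)(C)OC/C=C(\C)C=O | intermediate
4 | furan-3-ylmethanol | OCc1ccoc1 | starting material
5 | 3-[(4-methoxybenzyloxy)methyl]furan | COc1ccc(COCc2ccoc2)cc1 | intermediate
6 | 2-lithio-3-[(4-methoxybenzyloxy)methyl]furan | [Li]c1occc1COCc1ccc(OC)cc1 | intermediate
7 | dimethyl {3-[(4-methoxybenzyloxy)methyl]furan-2-yl}boronate | COB(OC)c1occc1COCc1ccc(OC)cc1 | intermediate
8 | 3-[(4-methoxybenzyloxy)methyl]furan-2(5H)-one | COc1ccc(COCC2=CCOC2=O)cc1 | intermediate
9 | 2-(tert-butyldimethylsilyloxy)-3-[(4-methoxybenzyloxy)methyl]furan | COc1ccc(COCc2ccoc2O[Si](C)(C)C(C)(C)C)cc1 | intermediate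
10 | O-trichlorosilyl ether of 11 | CC(C)(C)[Si](C)(C)OC/C=C(\C)[C@H](O[Si](Cl)(Cl)Cl)[C@@H]1OC(=O)C(COCc2ccc(OC)cc2)=C1 | intermediate
11 | (5R)-5-[(1S,2E)-4-(tert-butyldimethylsilyloxy)-1-hydroxy-2-methylbut-2-en-1-yl]-3-[(4-methoxybenzyloxy)methyl]furan-2(5H)-one | CC(C)(C)[Si](C)(C)OC/C=C(\C)[C@H](O)[C@@H]1OC(=O)C(COCc2ccc(OC)cc2)=C1 | intermediate
12 | (1S,2E)-4-(tert-butyldimethylsilyloxy)-1-[(2R)-4-{[(4-methoxybenzyl)oxy]methyl}-5-oxo-2,5-dihydrofuran-2-yl]-2-methylbut-2-en-1-yl acetate | CC(C)(C)[Si](C)(C)OC/C=C(\C)[C@H](OC(C)=O)[C@@H]1OC(=O)C(COCc2ccc(OC)cc2)=C1 | intermediate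
13 | (1S,2E)-4-(tert-butyldimethylsilyloxy)-1-[(2R)-4-(hydroxymethyl)-5-oxo-2,5-dihydrofuran-2-yl]-2-methylbut-2-en-1-yl acetate | CC(C)(C)[Si](C)(C)OC/C=C(\C)[C@H](OC(C)=O)[C@@H]1OC(=O)C(CO)=C1 | intermediate
14 | (1S,2E)-1-[(2R)-4-(bromomethyl)-5-oxo-2,5-dihydrofuran-2-yl]-4-(tert-butyldimethylsilyloxy)-2-methylbut-2-en-1-yl acetate | CC(C)(C)[Si](C)(C)OC/C=C(\C)[C@H](OC(C)=O)[C@@H]1OC(=O)C(CBr)=C1 | intermediate
15 | prop-2-yn-1-ol | C#CCO | starting material
16 | bromo[(1Z)-3-(bromomagnesiooxy)-2-methylprop-1-en-1-yl]magnesium | C/C(CO[Mg]Br)=C/[Mg]Br | intermediate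
17 | (2Z)-3-iodo-2-methylprop-2-en-1-ol | C/C(CO)=C/I | intermediate
18 | {[(2Z)-3-iodo-2-methylprop-2-en-1-yl]sulfanyl}benzene | C/C(CSc1ccccc1)=C/I | intermediate
19 | [(1Z)-2-methyl-3-(phenylsulfanyl)prop-1-en-1-yl]lithium | C/C(CSc1ccccc1)=C/[Li] | intermediate
20 | (2Z)-3-methyl-4-(phenylsulfanyl)but-2-enal | C/C(CSc1ccccc1)=C/C=O | intermediate
21 | dichloro({(5R)-5-[(1S,2E)-1-acetoxy-4-(tert-butyldimethylsilyloxy)-2-methylbut-2-en-1-yl]-2-oxo-2,5-dihydrofuran-3-yl}methyl)chromium | CC(C)(C)[Si](C)(C)OC/C=C(\C)[C@H](OC(C)=O)[C@@H]1OC(=O)C(C[Cr](Cl)Cl)=C1 | intermediate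
22 | (1S,2E)-4-(tert-butyldimethylsilyloxy)-1-{(2R,3S)-3-[(1R,2Z)-1-hydroxy-3-methyl-4-(phenylsulfanyl)but-2-en-1-yl]-4-methylidene-5-oxooxolan-2-yl}-2-methylbut-2-en-1-yl acetate (6R,7S,8R,9S) | CC(C)(C)[Si](C)(C)OC/C=C(\C)[C@H](OC(C)=O)[C@@H]1OC(=O)C(=C)[C@H]1[C@H](O)/C=C(C)\CSc1ccccc1 | intermediate
23 | 6-O-tert-butyldimethylsilyl ether of 22 (6R,7R,8R,9S; the C7 descriptor changes by priority only) | CC(C)(C)[Si](C)(C)OC/C=C(\C)[C@H](OC(C)=O)[C@@H]1OC(=O)C(=C)[C@H]1[C@H](O[Si](C)(C)C(C)(C)C)/C=C(C)\CSc1ccccc1 | intermediate
24 | (6R,7R,8R,9S)-2,6-bis(tert-butyldimethylsilyloxy)-3-(phenylsulfanyl)-2,3-secogermacra-1(10)E,4Z,11(13)-triene-8,9,12-triol | CC(C)(C)[Si](C)(C)OC/C=C(\C)[C@H](O)[C@H](O)[C@@H](C(=C)CO)[C@H](O[Si](C)(C)C(C)(C)C)/C=C(C)\CSc1ccccc1 | intermediate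
25 | (6R,7R,8R,9S)-2,6-bis(tert-butyldimethylsilyloxy)-8,9-(isopropylidenedioxy)-3-(phenylsulfanyl)-2,3-secogermacra-1(10)E,4Z,11(13)-trien-12-ol | CC(C)(C)[Si](C)(C)OC/C=C(\C)[C@@H]1OC(C)(C)O[C@@H]1[C@@H](C(=C)CO)[C@H](O[Si](C)(C)C(C)(C)C)/C=C(C)\CSc1ccccc1 | intermediate
26 | 12-O-(4-methoxybenzyl) ether of 25 | CC(C)(C)[Si](C)(C)OC/C=C(\C)[C@@H]1OC(C)(C)O[C@@H]1[C@@H](C(=C)COCc1ccc(OC)cc1)[C@H](O[Si](C)(C)C(C)(C)C)/C=C(C)\CSc1ccccc1 | intermediate
27 | (6R,7R,8R,9S)-2,6-bis(tert-butyldimethylsilyloxy)-8,9-(isopropylidenedioxy)-12-(4-methoxybenzyloxy)-3-(phenylsulfonyl)-2,3-secogermacra-1(10)E,4Z,11(13)-triene | CC(C)(C)[Si](C)(C)OC/C=C(\C)[C@@H]1OC(C)(C)O[C@@H]1[C@@H](C(=C)COCc1ccc(OC)cc1)[C@H](O[Si](C)(C)C(C)(C)C)/C=C(C)\CS(=O)(=O)c1ccccc1 | intermediate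
28 | 3-lithio derivative of 27 | CC(C)(C)[Si](C)(C)OC/C=C(\C)[C@@H]1OC(C)(C)O[C@@H]1[C@@H](C(=C)COCc1ccc(OC)cc1)[C@H](O[Si](C)(C)C(C)(C)C)/C=C(C)\C([Li])S(=O)(=O)c1ccccc1 | intermediate
29 | 3-lithio derivative of 30 | CC(C)(C)[Si](C)(C)OC/C=C(\C)[C@@H]1OC(C)(C)O[C@@H]1[C@@H](C(=C)COCc1ccc(OC)cc1)[C@H](O[Si](C)(C)C(C)(C)C)/C=C(C)\C([Li])(S(=O)(=O)c1ccccc1)S(=O)(=O)c1ccccc1 | intermediate
30 | (6R,7R,8R,9S)-2,6-bis(tert-butyldimethylsilyloxy)-8,9-(isopropylidenedioxy)-12-(4-methoxybenzyloxy)-3,3-bis(phenylsulfonyl)-2,3-secogermacra-1(10)E,4Z,11(13)-triene | CC(C)(C)[Si](C)(C)OC/C=C(\C)[C@@H]1OC(C)(C)O[C@@H]1[C@@H](C(=C)COCc1ccc(OC)cc1)[C@H](O[Si](C)(C)C(C)(C)C)/C=C(C)\C(S(=O)(=O)c1ccccc1)S(=O)(=O)c1ccccc1 | intermediate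
31 | 2-hydroxy compound from 30 (C2 silyl ether removed) | OC/C=C(\C)[C@@H]1OC(C)(C)O[C@@H]1[C@@H](C(=C)COCc1ccc(OC)cc1)[C@H](O[Si](C)(C)C(C)(C)C)/C=C(C)\C(S(=O)(=O)c1ccccc1)S(=O)(=O)c1ccccc1 | intermediate
32 | methyl carbonate of 31 (acyclic precursor of the key step) | COC(=O)OC/C=C(\C)[C@@H]1OC(C)(C)O[C@@H]1[C@@H](C(=C)COCc1ccc(OC)cc1)[C@H](O[Si](C)(C)C(C)(C)C)/C=C(C)\C(S(=O)(=O)c1ccccc1)S(=O)(=O)c1ccccc1 | intermediate
33 | bis(triphenylphosphine)allylpalladium cation with C3 carbanion (zwitterion, drawn in the η1 form) | c1ccc(cc1)P(c1ccccc1)(c1ccccc1)[Pd+](P(c1ccccc1)(c1ccccc1)c1ccccc1)C/C=C(\C)[C@@H]1OC(C)(C)O[C@@H]1[C@@H](C(=C)COCc1ccc(OC)cc1)[C@H](O[Si](C)(C)C(C)(C)C)/C=C(C)\[C-](S(=O)(=O)c1ccccc1)S(=O)(=O)c1ccccc1 | intermediate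
34 | (6R,7R,8R,9S)-6-(tert-butyldimethylsilyloxy)-8,9-(isopropylidenedioxy)-12-(4-methoxybenzyloxy)-3,3-bis(phenylsulfonyl)germacra-1(10)E,4Z,11(13)-triene | CC1(C)O[C@@H]2[C@@H](C(=C)COCc3ccc(OC)cc3)[C@H](O[Si](C)(C)C(C)(C)C)/C=C(C)\C(S(=O)(=O)c3ccccc3)(S(=O)(=O)c3ccccc3)C/C=C(\C)[C@@H]2O1 | intermediate
35 | 3-(phenylsulfonyl) analogue of 34 (both C3 epimers) | CC1(C)O[C@@H]2[C@@H](C(=C)COCc3ccc(OC)cc3)[C@H](O[Si](C)(C)C(C)(C)C)/C=C(C)\C(S(=O)(=O)c3ccccc3)C/C=C(\C)[C@@H]2O1 | intermediate
36 | (6R,7R,8R,9S)-6-(tert-butyldimethylsilyloxy)-8,9-(isopropylidenedioxy)-12-(4-methoxybenzyloxy)germacra-1(10)E,4Z,11(13)-triene | CC1(C)O[C@@H]2[C@@H](C(=C)COCc3ccc(OC)cc3)[C@H](O[Si](C)(C)C(C)(C)C)/C=C(C)\CC/C=C(\C)[C@@H]2O1 | intermediate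
37 | (6R,7R,8R,9S)-6-(tert-butyldimethylsilyloxy)-8,9-(isopropylidenedioxy)germacra-1(10)E,4Z,11(13)-trien-12-ol | CC1(C)O[C@@H]2[C@@H](C(=C)CO)[C@H](O[Si](C)(C)C(C)(C)C)/C=C(C)\CC/C=C(\C)[C@@H]2O1 | intermediate
38 | corresponding 12-al (enal) | CC1(C)O[C@@H]2[C@@H](C(=C)C=O)[C@H](O[Si](C)(C)C(C)(C)C)/C=C(C)\CC/C=C(\C)[C@@H]2O1 | intermediate
39 | corresponding 12-oic acid | CC1(C)O[C@@H]2[C@@H](C(=C)C(=O)O)[C@H](O[Si](C)(C)C(C)(C)C)/C=C(C)\CC/C=C(\C)[C@@H]2O1 | intermediate
40 | (6R,7R,8R,9S)-6-(tert-butyldimethylsilyloxy)-8,9-dihydroxygermacra-1(10)E,4Z,11(13)-trien-12-oic acid | O[C@@H]1[C@@H](C(=C)C(=O)O)[C@H](O[Si](C)(C)C(C)(C)C)/C=C(C)\CC/C=C(\C)[C@@H]1O | intermediate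
41 | (6R,7R,8R,9S)-6-(tert-butyldimethylsilyloxy)-9-hydroxygermacra-1(10)E,4Z,11(13)-trien-12,8-olide | C=C1C(=O)O[C@@H]2[C@@H]1[C@H](O[Si](C)(C)C(C)(C)C)/C=C(C)\CC/C=C(\C)[C@@H]2O | intermediate
42 | (6R,7R,8R,9S)-6-(tert-butyldimethylsilyloxy)-9-(2-methylpropanoyloxy)germacra-1(10)E,4Z,11(13)-trien-12,8-olide | C=C1C(=O)O[C@@H]2[C@@H]1[C@H](O[Si](C)(C)C(C)(C)C)/C=C(C)\CC/C=C(\C)[C@@H]2OC(=O)C(C)C | intermediate
43 | (6R,7S,8R,9S)-6-hydroxy-9-(2-methylpropanoyloxy)germacra-1(10)E,4Z,11(13)-trien-12,8-olide | C=C1C(=O)O[C@@H]2[C@@H]1[C@H](O)/C=C(C)\CC/C=C(\C)[C@@H]2OC(=O)C(C)C | intermediate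
44 | (4S,5R,6S,7S,8R,9S)-4,5-epoxy-6-hydroxy-9-(2-methylpropanoyloxy)germacra-1(10)E,11(13)-dien-12,8-olide (CNP0220196.2) | C=C1C(=O)O[C@@H]2[C@@H]1[C@H](O)[C@H]1O[C@@]1(C)CC/C=C(\C)[C@@H]2OC(=O)C(C)C | target

## Step count and least certain steps

Total: 29 steps. Longest linear sequence: 25 steps (from 4 through steps 2–8 and 12–29); 23 steps from 1.

Step 21 (key step). Intermolecular alkylation may outrun a strained ten-membered closure, attack may go to the substituted terminus C10, and palladium may slowly ionize the allylic sulfonyl groups of substrate or product with migration of sulfinate. The fallback closes the same bond without palladium, by alkylating a sulfone-stabilized allyl carbanion with an allylic bromide. It sets out from 27: HF·pyridine frees the C2 allylic alcohol F1, CBr4/PPh3 turns it into the C2 allylic bromide F2, and slow addition of F2 to LiN(SiMe3)2 in THF at −78 to 0 °C and 1 mM closes C2–C3 by SN2 displacement. The product is 35, where the route goes on with step 23.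

Step 5. The relative configuration may come out syn instead of anti, or the catalyst may deliver to the other aldehyde face, because furan-derived dienolates are less well mapped with this catalyst class than acyclic ones. The fallback sets C9 by inversion instead of by the catalyst. It sets out from 3 and 9: with the mirror-image (S,S)-catalyst a syn-selective addition gives the (8R,9R) syn adduct F3, and Mitsunobu esterification of F3 with acetic acid (PPh3, diisopropyl azodicarboxylate) inverts C9 and returns to the route at 12.

Step 12. Simple diastereoselection at C6 may be low if the allylchromium reacts through a boat or an open arrangement, and addition through C13 instead of C7 is possible at the hindered γ-carbon. The fallback uses a stereospecific allylboration through a closed chair instead of the chromium reagent. It sets out from 14: bis(pinacolato)diboron with catalytic Pd2(dba)3 [tris(dibenzylideneacetone)dipalladium] gives the allyl pinacol boronate F4, and heating F4 with 20 in toluene (2-alkoxycarbonyl allylboronate addition) puts O6 anti to C8 and C7 trans to C8, returning at 22.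

Step 23. Hydride may be delivered to C5 instead of C3 (shift of the alkene to C3=C4), or the π-allyl complex may isomerize and erode the Z geometry, because both termini are secondary here. The fallback replaces the palladium hydride by electron-transfer cleavage: from 35, sodium amalgam (Na/Hg) with Na2HPO4 in MeOH/THF at −20 °C gives 36 directly; it makes no new compound.

Step 26. Loss of the C6 silyl ether in warm aqueous acid would leave two γ-hydroxyls competing for the acid, and protonation of the diene could start a transannular cyclization. The fallback avoids aqueous acid on the seco acid and forms the lactone by oxidation. It sets out from 37: ketal exchange with pyridinium p-toluenesulfonate in methanol at room temperature gives the 8,9,12-triol F5, and 2,2,6,6-tetramethylpiperidine-1-oxyl with PhI(OAc)2 oxidizes the primary alcohol of F5 through the lactol to the lactone, returning at 41.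

## Further compounds

F1 | step 21 | C2 alcohol of sulfone 27 (primary silyl ether removed) | OC/C=C(\C)[C@@H]1OC(C)(C)O[C@@H]1[C@@H](C(=C)COCc1ccc(OC)cc1)[C@H](O[Si](C)(C)C(C)(C)C)/C=C(C)\CS(=O)(=O)c1ccccc1
F2 | step 21 | C2 allylic bromide from F1 | BrC/C=C(\C)[C@@H]1OC(C)(C)O[C@@H]1[C@@H](C(=C)COCc1ccc(OC)cc1)[C@H](O[Si](C)(C)C(C)(C)C)/C=C(C)\CS(=O)(=O)c1ccccc1
F3 | step 5 | (5R)-5-[(1R,2E)-4-(tert-butyldimethylsilyloxy)-1-hydroxy-2-methylbut-2-en-1-yl]-3-[(4-methoxybenzyloxy)methyl]furan-2(5H)-one (syn adduct) | CC(C)(C)[Si](C)(C)OC/C=C(\C)[C@@H](O)[C@@H]1OC(=O)C(COCc2ccc(OC)cc2)=C1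
F4 | step 12 | allyl pinacol boronate from 14 (CH2Br replaced by CH2B(pin)) | CC(C)(C)[Si](C)(C)OC/C=C(\C)[C@H](OC(C)=O)[C@@H]1OC(=O)C(CB2OC(C)(C)C(C)(C)O2)=C1
F0 | step 23 | none | none
F5 | step 26 | (6R,7R,8R,9S)-6-(tert-butyldimethylsilyloxy)germacra-1(10)E,4Z,11(13)-triene-8,9,12-triol | O[C@@H]1[C@@H](C(=C)CO)[C@H](O[Si](C)(C)C(C)(C)C)/C=C(C)\CC/C=C(\C)[C@@H]1O
A1 | alternative 1 | ten-membered (Z)-allylic alcohol, 13-nor 12,8-lactone (C11 unsubstituted), 9-isobutyrate, 4,5-alkene | C1C(=O)O[C@@H]2[C@@H]1[C@H](O)/C=C(C)\CC/C=C(\C)[C@@H]2OC(=O)C(C)C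
A2 | alternative 1 | seco C6 aldehyde with (Z)-alkenyl iodide at C5 | C1C(=O)O[C@H]([C@@H]1C=O)[C@@H](OC(=O)C(C)C)/C(C)=C/CC/C(C)=C\I
A3 | alternative 2 | (1(10)E,4Z)-cyclodecadien-9-one with 6-methoxymethyl ether, 7-(2-methyl-1,3-dioxolan-2-yl) and 8-silyl ether | CC(C)(C)[Si](C)(C)O[C@@H]1[C@@H](C2(C)OCCO2)[C@H](OCOC)/C=C(C)\CC/C=C(\C)C1=O
A4 | alternative 2 | cyclohex-2-enone partner (C5–C10 ring) with the same C6, C7 and C8 substituents | CC1=C[C@@H](OCOC)[C@H](C2(C)OCCO2)[C@@H](O[Si](C)(C)C(C)(C)C)C1=O
A5 | alternative 2 | 1-methylcyclobutene | CC1=CCC1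
A6 | alternative 3 | ten-membered C6 ketone with fused lactol methyl ether and C9 4-methoxybenzyl ether | C1[C@H](OC)O[C@@H]2[C@@H]1C(=O)/C=C(C)\CC/C=C(\C)[C@@H]2OCc1ccc(OC)cc1
A7 | alternative 3 | (1S,6S)-trans-dialkenylcyclohex-4-en-6-ol: C6 carries hydroxyl and a 2-methoxy-2,3-dihydrofuran-4-yl group, C1 a (Z)-1-(4-methoxybenzyloxy)prop-1-en-2-yl group | O[C@@]1(C2=CO[C@@H](OC)C2)C=C(C)CC[C@H]1/C(C)=C\OCc1ccc(OC)cc1
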